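**Plan**

1. Locants follow the labdane skeleton (ring A = C1–C5 + C10, ring B = C5–C10, side chain C11–C16; β = the ring-B face carrying the C10 methyl). Ring B with H-5, the C8 methyl on a C7=C8 alkene and an oxygenated C9 is (S)-carvone; its isopropenyl carbon is C4, one bond (C3–C4) short of ring A once a three-carbon acceptor chain sits on C10.
2. Retrosynthetic cuts: O–C15 of the enol ether; the C7–O, C8–O and C6=O oxidation pattern; C14–C15; the C9–O–C13 ether; C12–C13; C9–C11; C3–C4 of ring A; C10–C1 and C10–CH3.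
3. Forward order: carvone ring B → two enolate alkylations at C10 → ring A by hydrogen-atom-transfer radical cyclisation onto a vinyl sulfone → C9 side chain → spiro tetrahydrofuran → oxygenation of C6, C8 and C7 → dihydrofuran closed last.
4. Stereochemistry: C5 from (S)-carvone; C10 by methylation anti to isopropenyl (hence the cis ring fusion); C9 by vinyl addition anti to the axial C1 methylene; C13 by Sharpless epoxidation and invertive ring opening; C8 by hydroxyl-directed epoxidation from a C6 carbinol; C7 by Rubottom oxidation anti to the C8 acetate.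

Key step: step 4

Remark: the descriptors of the given structure place H-5 and the C10 methyl on the same face (cis A/B fusion, 5β-H); the route is built for exactly this relative configuration.

**Route**

Step 1
Reactants: 1 (S)-carvone; 2 2,3-dibromopropene
Product: 3 (5S,6R)-6-(2-bromoprop-2-en-1-yl)-2-methyl-5-(prop-1-en-2-yl)cyclohex-2-en-1-one
Conditions: LiN(i-Pr)2, THF, −78 °C; then 2, −78 → −20 °C
Reagents that add atoms: none
Why: Kinetic α′-deprotonation of the enone and enolate alkylation with the allylic bromide (SN2 at CH2Br) is standard for carvone and places the new group trans to the neighbouring isopropenyl group; this centre is re-formed in step 2.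

Step 2
Reactants: 3 bromoallyl carvone
Product: 4 (5R,6S)-6-(2-bromoprop-2-en-1-yl)-2,6-dimethyl-5-(prop-1-en-2-yl)cyclohex-2-en-1-one
Conditions: LiN(i-Pr)2, THF, −78 → −20 °C; then MeI, DMPU, −78 → 0 °C
Reagents that add atoms: iodomethane, CI
Why: Second α′-enolate alkylation: with the bromoallyl group in the enolate plane the C5 isopropenyl group turns pseudoaxial and shields one face, so iodomethane should add anti to it and create the quaternary centre (future C10) with methyl trans and the three-carbon tether cis to isopropenyl.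

Step 3
Reactants: 4 bromoallyl methyl carvone; 5 sodium benzenesulfinate (PhSO2Na)
Product: 6 (5R,6S)-2,6-dimethyl-6-[2-(phenylsulfonyl)prop-2-en-1-yl]-5-(prop-1-en-2-yl)cyclohex-2-en-1-one
Conditions: CuI (copper monoiodide, 20 mol%), N,N′-dimethylethylenediamine (40 mol%), DMSO, 100 °C
Reagents that add atoms: none
Why: Ullmann-type copper-catalysed C–S coupling of the alkenyl bromide with the sulfinate salt gives the alkenyl sulfone without moving the double bond, and the neutral conditions leave the enone and the isopropenyl group untouched.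

Step 4
Reactants: 6 sulfonylallyl methyl carvone
Product: 7 2-(phenylsulfonyl)-11,12,13,14,15,16-hexanor-5β-labd-7-en-9-one (cis-fused, C2 epimer mixture)
Conditions: Fe(acac)3 (30 mol%), PhSiH3 (3 equiv), EtOH/ethylene glycol (5:1), 60 °C
Reagents that add atoms: none
Why: Fe(acac)3 and PhSiH3 generate an iron hydride in ethanol that hands one hydrogen atom to the terminal carbon of the isopropenyl group, so that C4 becomes a tertiary, electron-rich radical flanked by two methyl groups; C4 then bonds to the sulfone-free alkene terminus C3, and the radical left next to sulfur at C2 takes an electron from divalent iron and a proton from the solvent. The closest known reaction type is the iron-hydride-initiated reductive coupling of an unactivated alkene with an electron-poor alkene (Giese-type addition), used here intramolecularly. Ring A (C1–C5, C10) closes in the 6-endo-trig mode through the new C3–C4 bond. No lasting stereocentre is formed: C4 becomes a gem-dimethyl carbon, the sulfonyl-bearing C2 is erased in step 6, and the cis ring fusion is already fixed by C5 and C10 of 6. The step needs hydrogen-atom transfer to the isopropenyl group rather than to the enone or the vinyl sulfone, which the preference of the metal hydride for electron-rich 1,1-disubstituted alkenes secures. It also needs 6-endo rather than 5-exo addition, which is secured by polarity matching and by the fully substituted, sulfonyl-bearing internal alkene carbon.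

Step 5
Reactants: 7 sulfonyl enone; 8 vinylmagnesium bromide (CH2=CHMgBr)
Product: 9 2-(phenylsulfonyl)-13,14,15,16-tetranor-5β-labda-7,11-dien-9α-ol (C2 epimer mixture)
Conditions: 8 (3 equiv), CeCl3 (3.3 equiv), THF, −78 °C; then 7, −78 → 0 °C
Reagents that add atoms: none
Why: Organocerium 1,2-addition to the hindered enone (no conjugate addition, no deprotonation next to the sulfone) should occur axially on the β-face of C9, anti to the axial C1 methylene of the folded ring A, which sets the 9α-hydroxyl and the 9β-vinyl group.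

Step 6
Reactants: 9 sulfonyl dienol
Product: 10 13,14,15,16-tetranor-5β-labda-7,11-dien-9α-ol
Conditions: sodium amalgam (6% Na in Hg), Na2HPO4, MeOH/THF, −20 → 0 °C
Reagents that add atoms: none
Why: Reductive desulfonylation by electron transfer from sodium amalgam removes the auxiliary sulfone as sulfinate; with the enone already converted into the tertiary allylic alcohol nothing else in the molecule is reducible under the phosphate-buffered conditions.

Step 7
Reactants: 10 dienol; 11 2-bromoprop-2-en-1-ol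
Product: 13 15-nor-5β-labda-7,13(14)-diene-9α,16-diol, via B-alkyl-9-BBN borane 12 (not isolated)
Conditions: 9-BBN (2.5 equiv), THF, rt; then 11, Pd(dppf)Cl2 (5 mol%), AsPh3 (10 mol%), Cs2CO3, DMF/THF/H2O, rt → 45 °C
Reagents that add atoms: none
Why: Hydroboration of the monosubstituted vinyl group with 9-BBN (the trisubstituted C7=C8 bond is too hindered) and B-alkyl Suzuki–Miyaura coupling of the borane with the alkenyl bromide join C12 to C13 and give the 2-substituted allylic alcohol directly.

Step 8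
Reactants: 13 diene diol
Product: 14 (13S)-13,14-epoxy-15-nor-5β-labd-7-ene-9α,16-diol
Conditions: Ti(OiPr)4 (10 mol%), L-(+)-diisopropyl tartrate (12 mol%), t-BuOOH, 4 Å MS, CH2Cl2, −20 °C
Reagents that add atoms: tert-butyl hydroperoxide, CC(C)(C)OO
Why: Sharpless asymmetric epoxidation of the primary allylic alcohol is reagent-controlled: L-(+)-tartrate delivers oxygen to the face that gives the (13S)-epoxide, while the hindered tertiary allylic alcohol at C9 and its trisubstituted alkene react far more slowly.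

Step 9
Reactants: 14 epoxy diol
Product: 15 (13R)-16-(tert-butyldimethylsilyloxy)-13,14-epoxy-15-nor-5β-labd-7-en-9α-ol (same spatial arrangement at C13 as in 14)
Conditions: TBSCl, imidazole, CH2Cl2, 0 °C
Reagents that add atoms: tert-butyldimethylsilyl chloride, CC(C)(C)[Si](C)(C)Cl
Why: Silylation of the primary hydroxyl with the silyl chloride and imidazole (no alkoxide, hence no Payne rearrangement) distinguishes the two one-carbon arms at C13 before ring closure; the tertiary hydroxyl is too hindered to react.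

Step 10
Reactants: 15 silyloxy epoxide
Product: 16 (13S)-16-(tert-butyldimethylsilyloxy)-9α,13-epoxy-15-nor-5β-labd-7-en-14-ol
Conditions: camphorsulfonic acid (10 mol%), CH2Cl2, −20 → 0 °C
Reagents that add atoms: none
Why: Acid-catalysed 5-exo epoxide opening by the C9 hydroxyl at the tertiary epoxide carbon, where Baldwin and Markovnikov preferences coincide, closes the spiro tetrahydrofuran with inversion at C13 and frees the C14 hydroxyl.

Step 11
Reactants: 16 spiro ether alcohol
Product: 17 (13R)-16-(tert-butyldimethylsilyloxy)-9α,13-epoxy-15-nor-5β-labd-7-en-14-al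
Conditions: Dess–Martin periodinane, NaHCO3, CH2Cl2, 0 °C → rt
Reagents that add atoms: none
Why: Dess–Martin oxidation of the neopentyl-type primary alcohol gives an aldehyde without α-hydrogen, so C13 cannot epimerise, and immediate oxidation also excludes silyl migration between the two C13 arms.

Step 12
Reactants: 17 aldehyde
Product: 18 (13S)-16-(tert-butyldimethylsilyloxy)-9α,13-epoxy-5β-labd-7-en-14-yne
Conditions: MeC(O)C(N2)P(O)(OMe)2, K2CO3, MeOH, 0 °C → rt
Reagents that add atoms: dimethyl (1-diazo-2-oxopropyl)phosphonate, CC(=O)C(=[N+]=[N-])P(=O)(OC)OC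
Why: Seyferth–Gilbert homologation with the Ohira–Bestmann reagent converts the non-enolisable aldehyde into the terminal alkyne C14≡C15 under carbonate conditions that the silyl ether tolerates.

Step 13
Reactants: 18 alkyne
Product: 19 (13S)-16-(tert-butyldimethylsilyloxy)-9α,13-epoxy-5β-labd-7-en-14-yn-6-one
Conditions: CrO3 (15 equiv), 3,5-dimethylpyrazole (15 equiv), CH2Cl2, −20 °C
Reagents that add atoms: chromium trioxide, O=[Cr](=O)=O
Why: Allylic oxidation of the ring methylene C6 by the CrO3–3,5-dimethylpyrazole complex gives the conjugated 7-en-6-one; C9 is now an ether, so no oxidative allylic transposition can occur, and the alkyne, the silyl ether and the fully substituted ether carbons offer no competing oxidisable position.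

Step 14
Reactants: 19 enone
Product: 20 (13S)-16-(tert-butyldimethylsilyloxy)-9α,13-epoxy-5β-labd-7-en-14-yn-6α-ol
Conditions: LiBH(s-Bu)3 (L-Selectride), THF, −78 °C
Reagents that add atoms: none
Why: 1,2-Reduction of the β,β-disubstituted enone by the bulky borohydride should take place from the β-face of C6, away from the axial C1 methylene, and give the pseudoaxial 6α-alcohol.

Step 15
Reactants: 20 allylic alcohol
Product: 21 (13S)-16-(tert-butyldimethylsilyloxy)-7α,8α:9α,13-diepoxy-5β-labd-14-yn-6α-ol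
Conditions: VO(acac)2 (5 mol%), t-BuOOH, CH2Cl2, 0 °C → rt
Reagents that add atoms: tert-butyl hydroperoxide, CC(C)(C)OO
Why: Vanadium-catalysed hydroxyl-directed epoxidation of the cyclic allylic alcohol delivers oxygen syn to the 6α-hydroxyl, which places the C8–O bond on the α-face, cis to the C9–O bond.

Step 16
Reactants: 21 epoxy alcohol
Product: 22 (13S)-16-(tert-butyldimethylsilyloxy)-7α,8α:9α,13-diepoxy-5β-labd-14-yn-6-one
Conditions: Dess–Martin periodinane, NaHCO3, CH2Cl2, rt
Reagents that add atoms: none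
Why: Buffered Dess–Martin oxidation of the secondary alcohol gives the α,β-epoxy ketone without opening the epoxide.

Step 17
Reactants: 22 epoxy ketone
Product: 23 (13S)-16-(tert-butyldimethylsilyloxy)-9α,13-epoxy-8α-hydroxy-5β-labd-14-yn-6-one
Conditions: SmI2 (2.2 equiv), THF/MeOH, −90 °C
Reagents that add atoms: none
Why: Reductive cleavage of the Cα–O bond of the α,β-epoxy ketone by SmI2 gives the β-hydroxy ketone, so C7 becomes CH2 while the C8–O bond and its α-configuration are kept.

Step 18
Reactants: 23 β-hydroxy ketone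
Product: 24 (13S)-8α-acetoxy-16-(tert-butyldimethylsilyloxy)-9α,13-epoxy-5β-labd-14-yn-6-one
Conditions: Ac2O, DMAP, pyridine, rt → 40 °C
Reagents that add atoms: acetic anhydride, CC(=O)OC(C)=O
Why: DMAP-catalysed acylation (Steglich-type) esterifies the hindered tertiary hydroxyl, and the weakly basic pyridine medium keeps β-elimination of the resulting β-acetoxy ketone slow.

Step 19
Reactants: 24 β-acetoxy ketone
Product: 25 (13S)-8α-acetoxy-16-(tert-butyldimethylsilyloxy)-9α,13-epoxy-6-(trimethylsilyloxy)-5β-labd-6-en-14-yne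
Conditions: Me3SiOTf, Et3N, CH2Cl2, −78 → 0 °C
Reagents that add atoms: trimethylsilyl trifluoromethanesulfonate, C[Si](C)(C)OS(=O)(=O)C(F)(F)F
Why: Soft enolisation with silyl triflate and amine forms the silyl enol ether toward C7 without a metal enolate that could expel the β-acetoxy group, H-5 being shielded by the quaternary C4 and C10.

Step 20
Reactants: 25 silyl enol ether
Product: 27 (13S)-8α-acetoxy-9α,13-epoxy-7β,16-dihydroxy-5β-labd-14-yn-6-one, via 6β,7β-epoxy silyl ether 26 (not isolated)
Conditions: dimethyldioxirane, acetone/CH2Cl2, −78 → −20 °C; evaporation; then HF·pyridine, pyridine, THF, 0 °C → rt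
Reagents that add atoms: dimethyldioxirane, CC1(C)OO1
Why: Rubottom oxidation: the dioxirane should epoxidise the silyl enol ether axially on the β-face, anti to the pseudoaxial 8α-acetoxy group, and fluoride then opens the silyloxy epoxide to the 7β-hydroxy ketone and removes the primary silyl ether in the same operation.

Step 21
Reactants: 27 alkynol ketol
Product: 28 (5R,7R,8R,9S,10S,13S)-8-acetoxy-9,13:15,16-diepoxy-7-hydroxylabd-14-en-6-one (target)
Conditions: Et3N·Mo(CO)5 (25 mol%, preformed from Mo(CO)6, Et3N, Et2O, hν 350 nm), Et2O, rt, dark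
Reagents that add atoms: none
Why: Molybdenum-carbonyl-catalysed cycloisomerisation of a 1-alkyn-4-ol (terminal alkyne to metal vinylidene, then 5-endo attack of the C16 hydroxyl on C15) is a known entry to 2,3-dihydrofurans, and its amine-buffered, non-acidic medium preserves the acid-labile spiro enol ether, which is why this ring is closed last.

**Compound list**

1 | (S)-carvone, (5S)-2-methyl-5-(prop-1-en-2-yl)cyclohex-2-en-1-one | CC1=CC[C@@H](CC1=O)C(C)=C | starting material
2 | 2,3-dibromopropene | BrCC(Br)=C | starting material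
3 | (5S,6R)-6-(2-bromoprop-2-en-1-yl)-2-methyl-5-(prop-1-en-2-yl)cyclohex-2-en-1-one (bromoallyl trans to isopropenyl) | CC1=CC[C@H](C(C)=C)[C@@H](CC(Br)=C)C1=O | intermediate
4 | (5R,6S)-6-(2-bromoprop-2-en-1-yl)-2,6-dimethyl-5-(prop-1-en-2-yl)cyclohex-2-en-1-one (6-methyl trans, bromoallyl cis to isopropenyl) | CC1=CC[C@H](C(C)=C)[C@](C)(CC(Br)=C)C1=O | intermediate
5 | sodium benzenesulfinate, PhSO2Na | [Na+].[O-]S(=O)c1ccccc1 | starting material
6 | (5R,6S)-2,6-dimethyl-6-[2-(phenylsulfonyl)prop-2-en-1-yl]-5-(prop-1-en-2-yl)cyclohex-2-en-1-one (6-methyl trans to isopropenyl) | CC1=CC[C@H](C(C)=C)[C@](C)(CC(=C)S(=O)(=O)c2ccccc2)C1=O | intermediate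
7 | 2-(phenylsulfonyl)-11,12,13,14,15,16-hexanor-5β-labd-7-en-9-one (cis-fused 4,4,8,10-tetramethyl bicycle, H-5 and CH3-10 cis, C2 epimer mixture) | CC1=CC[C@@H]2C(C)(C)CC(S(=O)(=O)c3ccccc3)C[C@]2(C)C1=O | intermediate
8 | vinylmagnesium bromide, CH2=CHMgBr | C=C[Mg]Br | starting material
9 | 2-(phenylsulfonyl)-13,14,15,16-tetranor-5β-labda-7,11-dien-9α-ol (C2 epimer mixture) | CC1=CC[C@@H]2C(C)(C)CC(S(=O)(=O)c3ccccc3)C[C@]2(C)[C@@]1(O)C=C | intermediate
10 | 13,14,15,16-tetranor-5β-labda-7,11-dien-9α-ol | CC1=CC[C@@H]2C(C)(C)CCC[C@]2(C)[C@@]1(O)C=C | intermediate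
11 | 2-bromoprop-2-en-1-ol | OCC(Br)=C | starting material
12 | 12-(9-borabicyclo[3.3.1]nonan-9-yl)-13,14,15,16-tetranor-5β-labd-7-en-9α-ol | CC1=CC[C@@H]2C(C)(C)CCC[C@]2(C)[C@@]1(O)CCB1C2CCCC1CCC2 | intermediate
13 | 15-nor-5β-labda-7,13(14)-diene-9α,16-diol | CC1=CC[C@@H]2C(C)(C)CCC[C@]2(C)[C@@]1(O)CCC(=C)CO | intermediate
14 | (13S)-13,14-epoxy-15-nor-5β-labd-7-ene-9α,16-diol | CC1=CC[C@@H]2C(C)(C)CCC[C@]2(C)[C@@]1(O)CC[C@]3(CO)CO3 | intermediate
15 | (13R)-16-(tert-butyldimethylsilyloxy)-13,14-epoxy-15-nor-5β-labd-7-en-9α-ol | CC1=CC[C@@H]2C(C)(C)CCC[C@]2(C)[C@@]1(O)CC[C@]3(CO[Si](C)(C)C(C)(C)C)CO3 | intermediate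
16 | (13S)-16-(tert-butyldimethylsilyloxy)-9α,13-epoxy-15-nor-5β-labd-7-en-14-ol | CC1=CC[C@@H]2C(C)(C)CCC[C@]2(C)[C@@]13CC[C@@](CO[Si](C)(C)C(C)(C)C)(CO)O3 | intermediate
17 | (13R)-16-(tert-butyldimethylsilyloxy)-9α,13-epoxy-15-nor-5β-labd-7-en-14-al | CC1=CC[C@@H]2C(C)(C)CCC[C@]2(C)[C@@]13CC[C@@](CO[Si](C)(C)C(C)(C)C)(C=O)O3 | intermediate
18 | (13S)-16-(tert-butyldimethylsilyloxy)-9α,13-epoxy-5β-labd-7-en-14-yne | CC1=CC[C@@H]2C(C)(C)CCC[C@]2(C)[C@@]13CC[C@@](CO[Si](C)(C)C(C)(C)C)(C#C)O3 | intermediate
19 | (13S)-16-(tert-butyldimethylsilyloxy)-9α,13-epoxy-5β-labd-7-en-14-yn-6-one | CC1=CC(=O)[C@@H]2C(C)(C)CCC[C@]2(C)[C@@]13CC[C@@](CO[Si](C)(C)C(C)(C)C)(C#C)O3 | intermediate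
20 | (13S)-16-(tert-butyldimethylsilyloxy)-9α,13-epoxy-5β-labd-7-en-14-yn-6α-ol | CC1=C[C@H](O)[C@@H]2C(C)(C)CCC[C@]2(C)[C@@]13CC[C@@](CO[Si](C)(C)C(C)(C)C)(C#C)O3 | intermediate
21 | (13S)-16-(tert-butyldimethylsilyloxy)-7α,8α:9α,13-diepoxy-5β-labd-14-yn-6α-ol | C[C@@]14O[C@@H]1[C@H](O)[C@@H]2C(C)(C)CCC[C@]2(C)[C@@]43CC[C@@](CO[Si](C)(C)C(C)(C)C)(C#C)O3 | intermediate
22 | (13S)-16-(tert-butyldimethylsilyloxy)-7α,8α:9α,13-diepoxy-5β-labd-14-yn-6-one | C[C@@]14O[C@@H]1C(=O)[C@@H]2C(C)(C)CCC[C@]2(C)[C@@]43CC[C@@](CO[Si](C)(C)C(C)(C)C)(C#C)O3 | intermediate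
23 | (13S)-16-(tert-butyldimethylsilyloxy)-9α,13-epoxy-8α-hydroxy-5β-labd-14-yn-6-one | C[C@@]1(O)CC(=O)[C@@H]2C(C)(C)CCC[C@]2(C)[C@@]13CC[C@@](CO[Si](C)(C)C(C)(C)C)(C#C)O3 | intermediate
24 | (13S)-8α-acetoxy-16-(tert-butyldimethylsilyloxy)-9α,13-epoxy-5β-labd-14-yn-6-one | CC(=O)O[C@]1(C)CC(=O)[C@@H]2C(C)(C)CCC[C@]2(C)[C@@]13CC[C@@](CO[Si](C)(C)C(C)(C)C)(C#C)O3 | intermediate
25 | (13S)-8α-acetoxy-16-(tert-butyldimethylsilyloxy)-9α,13-epoxy-6-(trimethylsilyloxy)-5β-labd-6-en-14-yne | CC(=O)O[C@]1(C)C=C(O[Si](C)(C)C)[C@@H]2C(C)(C)CCC[C@]2(C)[C@@]13CC[C@@](CO[Si](C)(C)C(C)(C)C)(C#C)O3 | intermediate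
26 | (13S)-8α-acetoxy-16-(tert-butyldimethylsilyloxy)-6β,7β:9α,13-diepoxy-6α-(trimethylsilyloxy)-5β-labd-14-yne | CC(=O)O[C@]1(C)[C@H]4O[C@@]4(O[Si](C)(C)C)[C@@H]2C(C)(C)CCC[C@]2(C)[C@@]13CC[C@@](CO[Si](C)(C)C(C)(C)C)(C#C)O3 | intermediate
27 | (13S)-8α-acetoxy-9α,13-epoxy-7β,16-dihydroxy-5β-labd-14-yn-6-one | CC(=O)O[C@]1(C)[C@@H](O)C(=O)[C@@H]2C(C)(C)CCC[C@]2(C)[C@@]13CC[C@@](CO)(C#C)O3 | intermediate
28 | (5R,7R,8R,9S,10S,13S)-8-acetoxy-9,13:15,16-diepoxy-7-hydroxylabd-14-en-6-one (8α-acetoxy, 7β-hydroxy, 5β-H) | CC(=O)O[C@]1(C)[C@@H](O)C(=O)[C@@H]2C(C)(C)CCC[C@]2(C)[C@@]12CC[C@@]1(C=COC1)O2 | target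

**Step count and risks**

Total step count: 21. Longest linear sequence: 21 steps, from (S)-carvone 1 to 28; the route is fully linear.

Steps most likely to fail:

Step 20 (together with the enol ether made in step 19). The C8 acetoxy group may be lost by β-elimination once C7 is enolised, or the oxidant may attack the enol ether on the α-face. The fallback sets out from 23 and moves the hydroxylation ahead of the acetylation. Treatment of 23 with excess KN(SiMe3)2 (THF, −78 °C) should give an alkoxide–enolate in which the C8 oxygen cannot leave. Hydroxylation with 2-(phenylsulfonyl)-3-phenyloxaziridine, anti to the axial C8 alkoxide, should give (13S)-16-(tert-butyldimethylsilyloxy)-9α,13-epoxy-7β,8α-dihydroxy-5β-labd-14-yn-6-one F1. The secondary hydroxyl is silylated (Et3SiCl, imidazole) to the 7-O-triethylsilyl ether of this diol F2, and the tertiary hydroxyl is acetylated (Ac2O, DMAP, pyridine) to the 8-O-acetyl-7-O-triethylsilyl derivative F3. HF·pyridine then removes both silyl groups and returns to the route at 27.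

Step 18. Acylation of the hindered tertiary hydroxyl may be slow, with competing retro-aldol cleavage or dehydration of the β-hydroxy ketone. The fallback sets out from 20 and brings in the acetate by addition to the alkene instead of by esterification. Bromoacetoxylation (N-bromosuccinimide, AcOH, NaOAc) should form the bromonium ion on the β-face and open it at the tertiary C8 from the α-face, giving (13S)-8α-acetoxy-7β-bromo-16-(tert-butyldimethylsilyloxy)-9α,13-epoxy-5β-labd-14-yn-6α-ol F4. Radical debromination (Bu3SnH, AIBN, toluene, 80 °C, high hydride concentration) gives (13S)-8α-acetoxy-16-(tert-butyldimethylsilyloxy)-9α,13-epoxy-5β-labd-14-yn-6α-ol F5. Dess–Martin oxidation of the C6 carbinol returns to the route at 24.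

Step 3. Insertion of copper into the hindered 2-bromoalkene may be sluggish, and the substrate may decompose at the temperature needed. The fallback sets out from 1 and introduces the sulfone together with the allyl group. Phenyl vinyl sulfone (commercial) is hydroxymethylated (paraformaldehyde, DABCO; Morita–Baylis–Hillman reaction) to 2-(phenylsulfonyl)prop-2-en-1-ol F6, which PBr3 converts into 3-bromo-2-(phenylsulfonyl)prop-1-ene F7. The lithium enolate of 1 (LiN(i-Pr)2, THF, −78 °C) is allylated with F7 by addition–elimination to (5S,6R)-2-methyl-6-[2-(phenylsulfonyl)prop-2-en-1-yl]-5-(prop-1-en-2-yl)cyclohex-2-en-1-one F8. Methylation (LiN(SiMe3)2, MeI, −78 °C) anti to isopropenyl returns to the route at 6.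

Further compounds
F1 | step 20 | (13S)-16-(tert-butyldimethylsilyloxy)-9α,13-epoxy-7β,8α-dihydroxy-5β-labd-14-yn-6-one | C[C@@]1(O)[C@@H](O)C(=O)[C@@H]2C(C)(C)CCC[C@]2(C)[C@@]13CC[C@@](CO[Si](C)(C)C(C)(C)C)(C#C)O3
F2 | step 20 | 7-O-triethylsilyl ether of F1 | C[C@@]1(O)[C@@H](O[Si](CC)(CC)CC)C(=O)[C@@H]2C(C)(C)CCC[C@]2(C)[C@@]13CC[C@@](CO[Si](C)(C)C(C)(C)C)(C#C)O3
F3 | step 20 | 8-O-acetyl-7-O-triethylsilyl derivative of F1 | CC(=O)O[C@]1(C)[C@@H](O[Si](CC)(CC)CC)C(=O)[C@@H]2C(C)(C)CCC[C@]2(C)[C@@]13CC[C@@](CO[Si](C)(C)C(C)(C)C)(C#C)O3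
F4 | step 18 | (13S)-8α-acetoxy-7β-bromo-16-(tert-butyldimethylsilyloxy)-9α,13-epoxy-5β-labd-14-yn-6α-ol | CC(=O)O[C@]1(C)[C@@H](Br)[C@H](O)[C@@H]2C(C)(C)CCC[C@]2(C)[C@@]13CC[C@@](CO[Si](C)(C)C(C)(C)C)(C#C)O3
F5 | step 18 | (13S)-8α-acetoxy-16-(tert-butyldimethylsilyloxy)-9α,13-epoxy-5β-labd-14-yn-6α-ol | CC(=O)O[C@]1(C)C[C@H](O)[C@@H]2C(C)(C)CCC[C@]2(C)[C@@]13CC[C@@](CO[Si](C)(C)C(C)(C)C)(C#C)O3
F6 | step 3 | 2-(phenylsulfonyl)prop-2-en-1-ol | OCC(=C)S(=O)(=O)c1ccccc1
F7 | step 3 | 3-bromo-2-(phenylsulfonyl)prop-1-ene | BrCC(=C)S(=O)(=O)c1ccccc1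
F8 | step 3 | (5S,6R)-2-methyl-6-[2-(phenylsulfonyl)prop-2-en-1-yl]-5-(prop-1-en-2-yl)cyclohex-2-en-1-one | CC1=CC[C@H](C(C)=C)[C@@H](CC(=C)S(=O)(=O)c2ccccc2)C1=O
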